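Temperature and time are what we reach for first, but at these settings we would reckon with the charges before either of them.

| setting | winter | autumn | elm | ash |
|---|---|---|---|---|
| starting material | 0.56 M | 1.5 M | 2.5 M | 0.80 M |
| partner | 1.44 M | 1.44 M | 1.44 M | 1.44 M |
| protic impurity | 0.40 M | 0.40 M | 0.400 M | 0.400 M |
| free catalyst | 0.40 mM | 0.40 mM | 0.40 mM | 0.40 mM |
| second catalyst | 4 mM | 4 mM | 4.0 mM | 4.0 mM |
| temperature | 95 °C | 110 °C |  |  |
| remark | run made earlier | run made earlier | at 100 °C throughout | at 100 °C until 4.0 h, from then on at 120 °C |
| time |  |  | 20 h | 20 h |

- winter (time / h: target / %, starting material / %): 0.833: 9.7, 79.8; 1.50: 21.0, 65.7; 3.00: 42.0, 44.6; 5.00: 60.3, 25.8; 10.0: 79.4, 6.7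
- autumn (time / h: target / %, starting material / %): 0.500: 11.9, 75.3; 1.50: 37.7, 45.3; 3.00: 59.2, 22.0; 5.00: 72.0, 9.1; 6.00: 75.2, 5.5

(each reading ± 0.5 percentage points)

- amounts and yields of target count crystals too
- given per volume of solution although it is solid: crystals
- the earlier runs were read with a standard deviation of 0.5 percentage points
- steps thought possible: second catalyst + open intermediate <-> catalyst intermediate; crystals <-> target; partner + catalyst intermediate <-> second catalyst + target; starting material + free catalyst <-> free catalyst + open intermediate; starting material + protic impurity -> quenched substrate

* the winner by amount of target, in percent of the starting material charged; "neither" if no more than 2 percentage points parts them (elm / ash / neither)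
* how much target is there at the end, in percent of the starting material charged: elm
* how much target is there at the end, in percent of the starting material charged: ash

Elm looks nearly like the autumn run: the same partner, protic impurity and catalysts, but more starting material and a bath at 100 °C against 110 °C. Each target takes one partner and each quenched substrate one protic impurity. So we ask what is left of the starting material once both charges have taken their full share. Elm has 0.660 M of this spare, which is [starting material] less [partner] less [protic impurity], all as charged. Elm's starting material is more than its partner and protic impurity together, so in elm the partner is the limiting reagent however far the quench runs, and the target heads for [partner] over [starting material], 57.6%.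

The autumn run has a spare of −0.340 M, and its last reading shows the other ending. After 6.00 h, its target leaves 0.312 M of partner against 0.0825 M of starting material, so starting material is the smaller remainder. In that reading target and starting material together make 80.7% of the charge, under the autumn run's ceiling of 96.0%.

If the quench takes its full share in elm, 26.4% of the charge is left over. Time has still to bring elm's target to its ceiling, and the winter run, at 95 °C and with another charge, read 25.8% of starting material after 5.00 h, which is shorter than elm's 20 h. We therefore commit to elm just under 57.6%.

Ash has a spare of −1.04 M, so its target is what the quench leaves. The last readings show 13.9% of the charge as neither target nor starting material in the winter run and 19.3% in the autumn run. Ash ends hotter than both, so we expect it under 80.7%, yet above elm.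

The forecast gives 57% for elm, 78% for ash and ash as the winner, saying of elm “leaving more than enough substrate”.

The flasks give 57.3% for elm and 74.7% for ash, so ash has more.

    second catalyst + open intermediate ⇌ catalyst intermediate (K = 5.41 /M, k = 14.4 /M/min, Ea = 74.0 kJ/mol, ΔH = −53.0 kJ/mol)
    crystals ⇌ target, rate k2*(cs2 - [target]) while solid is left; crystals form when [target] > cs2 (solubility = 0.100 M, k = 0.449 /min)
    partner + catalyst intermediate ⇌ second catalyst + target (K = 4.79, k = 15.1 /M/min, Ea = 56.0 kJ/mol, ΔH = −21.0 kJ/mol)
    starting material + free catalyst ⇌ free catalyst + open intermediate (K = 2.48, k = 12.4 /M/min, Ea = 47.0 kJ/mol, ΔH = −29.0 kJ/mol)
    starting material + protic impurity → quenched substrate (k = 0.00269 /M/min, Ea = 104 kJ/mol)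
    (constants at 100 °C)

Elm has come to rest in its target: ten times the time leaves it at 57.3%. At 20 h its spare stands in the flask as 0.743 M of starting material and open intermediate, which is close to the 0.660 M plus 0.0785 M of unused protic impurity. Ash has not come to rest. By 200 h its target falls to 55.6% while quenched substrate climbs from 22.4% to 41.8%. That run would undo the forecast's winner, since the two then stand within 2 percentage points.

A neighbour of elm charged with 0.58 M of partner has a spare of 1.52 M, its starting material being more than its partner and protic impurity together, and so a ceiling of 23.2%. It gives 23.1%.

The readings stem from a simulated flask for an exercise, noise included.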